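## Structural features

The target is a (2S)-flavanone: a chroman-4-one in which benzene ring A and pyranone ring C share the C4a–C8a bond, with the catechol ring B attached at C2. Ring A is a pentasubstituted phloroglucinol unit with a free 5-OH (hydrogen-bonded to the C4 carbonyl), a 7-methoxy group and, at C8 between O1 and the methoxy group, a (Z)-4-hydroxy-3-methylbut-2-enyl chain; C6 is its only CH. C2 is the single stereocentre; it is benzylic to ring B, bound to O1 and β to the ketone, so it has no stereogenic neighbour, but it is lost whenever base opens ring C to the 2′-hydroxychalcone or acid ionises the O1–C2 bond. The fragile elements are this centre, the Z-trisubstituted allylic alcohol (geometry lost through allyl cations, ring closure onto a neighbouring free phenol under acid), the oxidisable catechol and the benzylic, also allylic, CH2 at C8. The real difficulty is to set C2 next to a very electron-rich arene while three ring A oxygens are told apart and the chain is placed at C8, not C6, with its Z geometry intact. The key step reads O1–C8a–C4a–C4 as an o-quinone methide grown from a salicylaldehyde carbonyl (C4) and reads C2–C3 with ring B as a styrene, so that one [4+2] event forms C3–C4 and O1–C2 and closes ring C. The adduct holds C4 as a methyl ether, which is the alcohol level and not the ketone level, so one two-electron oxidation remains after ring closure.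

## Logic of the disconnections

**20 ⇒ 19.** The four O–Si bonds (three aryl, one alkyl) are cut last. The catechol, the C5 hydroxyl and the allylic alcohol are thus carried in masked form; the skeleton is not simplified, but every earlier step is freed from acidic OH groups and from the oxidisable catechol. The forward step must avoid base, because C2 of 19 and of 20 is erased by ring opening; fluoride in an acidic medium meets this demand.

**19 ⇒ 18 ⇒ 17.** The C4 carbonyl is taken back to the secondary alcohol 18 and then to the methyl ether 17; no skeletal bond is cut. The ring-forming step delivers C4 with one oxygen and one hydrogen, so an oxidation has to follow it. Hydrolysis and alcohol oxidation are preferred to a one-step quinone oxidation of the ether, because 17 holds a second benzylic (and allylic) CH2 on the same electron-rich ring and an allylic CH2–O group, both open to hydride abstraction. The forward demand is that C4 ionises and is captured by water without elimination towards C3 and without disturbing C2; both C4 epimers converge on 19.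

**17 ⇒ 14 + 10.** The C3–C4 and O1–C2 bonds are cut together. This removes ring C and both stereocentres of 17 at once and divides the molecule into two aromatic pieces of similar size. It demands control of absolute configuration by the acid catalyst, a single free phenol in 14 so that the chain ends at C8, and a chain protecting group that outlasts strong acid and methanol; hence a TBDPS and not a TBS ether on the allylic oxygen.

**14 ⇒ 13 ⇒ 12 + 7 ⇒ 11.** The O–Si bond on the less hindered phenol is cut first (13), then the aryl–CH2 bond between ring carbon C3 and the chain (12 + 7), then the O–CH3 bond (11). The C–C bond is made on 12 because its two free ring positions are equivalent by symmetry, so only one mono-alkylated product can form. The two phenols are told apart only afterwards, when the chain has made one of them hindered. The forward demands are C- over O-alkylation with retention of the Z geometry, and silylation of only the phenol remote from the chain.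

**10 ⇒ 9 ⇒ 8.** The vinyl C=C bond is cut back to the formyl group of 9 and a one-carbon ylide, and the two O–Si bonds lead back to 8. The styrene is thus two standard operations from a purchased compound; the only demand is that the aryl silyl ethers survive the ylide.

**7 ⇒ 6 ⇒ 5 ⇒ 4 ⇒ 3 ⇒ 1 + 2.** The C–Br bond is traced to 6, whose two oxygen termini are told apart by a silyl exchange through 5 and 4, and the trisubstituted C=C bond of 3 is cut into 1 and 2. The olefination fixes both the Z geometry and the identity of each terminus, so that the leaving group ends on the CH2 next to the alkene CH and the silyl ether on the CH2 next to the methyl-bearing carbon. The price is two protecting-group steps.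

## Other disconnections considered

**Alternative 1:** The cut removes three bonds of ring A (C8a–C8, C7–C6 and C8a–C4a), so the ring would be assembled from cyclobutenone A2 and alkoxyalkyne A3. On heating, A2 should open to a vinylketene, add A3 in a [2+2] sense, reopen and close by a six-electron electrocyclisation to phenol A1.
- In favour: the chain is written into A3 and arrives at the carbon between the phenol and the methoxy group with no choice between carbon and oxygen alkylation and none between C6 and C8. On this point it is better than the chosen plan, whose step 9 must win a C- against O-alkylation contest.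
- Against: the chosen plan buys ring A ready-made (11), whereas here it is built. A1 still lacks C4, ring C and the stereocentre, so the hard part of the problem is untouched. The ethoxy group of A1 would later have to be removed beside a methoxy group by chelation-assisted Lewis acid dealkylation, which is hard on the allylic silyl ether. A3 is a skipped enyne ynol ether that may not tolerate the annulation temperature.
- Comparison: on structure it solves the regiochemistry of ring A well and leaves the stereocentre open; on mechanism it is a clean pericyclic cascade; on step count it is clearly longer, since the steps after A1 would resemble steps 10 to 14 anyway.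

**Alternative 2:** Ring A is cut at C8–C8a and C5–C4a and added last. Diene A6 would add across the C4a=C8a bond of bromopyranone A5, and loss of HBr and methanol would aromatise the adduct to A4.
- In favour: the C2 stereocentre of A5 would be set beforehand by catalytic asymmetric hetero-Diels–Alder chemistry that stands on firm ground, which makes it better than the chosen plan on enantiocontrol. It is also better in that A4 arrives with the C4 ketone in place and with the 5-hydroxyl free and the 7-oxygen methylated, without any phenol differentiation.
- Against: the C4a=C8a bond of A5 belongs to a vinylogous ester and is donor-substituted by O1, so it is a reluctant dienophile even with the bromine. A6 carries the chain on its nucleophilic terminus and a skipped Z-alkene that can slip into conjugation during enol silylation. The heat or base needed for aromatisation can open ring C by β-elimination of the phenoxide and so endanger C2.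
- Comparison: on structure the two plans are equal in convergence; on mechanism the chosen plan closes the ring through a strongly polarised ion-pair process while this one depends on a weak dienophile; on step count they should be close.

**Alternative 3:** Only the C4–C4a bond is cut. Acid A8, activated as its mixed anhydride with (CF3CO)2O, would acylate the one free ortho position of its aryl ether ring and close ring C to A7 with the C2 centre already present.
- In favour: ring closure of 3-aryloxypropanoic acids is a classical chromanone synthesis. The carbonyl arrives at the right oxidation level, which is better than the chosen plan, where steps 12 and 13 are spent on this. Only one ortho position is free, so the regiochemistry of closure is as secure as in the chosen plan. The stereocentre would rest on known asymmetric reduction followed by etherification with inversion.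
- Against: that etherification joins a secondary benzylic carbinol to a phenol flanked by the chain, a case prone to elimination. The anhydride and the acid it releases meet a trisubstituted alkene, silyl ethers and a ring A that can be trifluoroacetylated at C6. The activated β-aryloxy acid can lose the phenol by elimination. The ring B acetates of A7, needed to keep the benzylic ether from ionising, must be removed at the end under conditions the base-sensitive flavanone tolerates poorly. The phenol needed for A8 has no symmetry, so placing the chain is harder than with 12.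
- Comparison: the step count should be similar; the mechanism is more robust in principle but harsher in practice; the chosen plan keeps the sensitive chain away from strong electrophiles.

Key step: step 11

Assumption: the sense of asymmetric induction of the chiral acid cannot be read from precedent, so the catalyst antipode (both derive from (R)- or (S)-BINOL) that gives (2S,4S)-17 is taken to be identified in a first run; 1, 2, 8 and 11 are taken as purchased.

Abbreviations: TBS = tert-butyldimethylsilyl; TBDPS = tert-butyldiphenylsilyl.

## Route

Step 1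
Reactants: 1 (tert-butyldimethylsilyloxy)acetaldehyde; 2 methyl 2-[bis(2,2,2-trifluoroethoxy)phosphoryl]propanoate
Product: 3 methyl (2Z)-4-(TBSO)-2-methylbut-2-enoate
Conditions: 2, KN(SiMe3)2, 18-crown-6, THF, −78 °C; then 1
Reagents that add atoms: none
Why: Still–Gennari olefination: the electron-poor phosphonate under dissociating conditions lets the oxaphosphetane collapse before it equilibrates, so the kinetic Z-trisubstituted enoate should form. The aldehyde carbon becomes the terminus that later carries bromide, which a mono-protection of the Z-diol from citraconic anhydride could not guarantee, because its two primary allylic hydroxyls differ too little and the less hindered one is the one that must become the leaving group.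

Step 2
Reactants: 3 methyl (2Z)-4-(TBSO)-2-methylbut-2-enoate
Product: 4 (2Z)-4-(TBSO)-2-methylbut-2-en-1-ol
Conditions: i-Bu2AlH (2.2 equiv), CH2Cl2, −78 °C; aq. KNaC4H4O6 work-up
Reagents that add atoms: none
Why: 1,2-Reduction of the conjugated ester by the aluminium hydride at low temperature should give the allylic alcohol without touching the silyl ether or the alkene geometry.

Step 3
Reactants: 4 (2Z)-4-(TBSO)-2-methylbut-2-en-1-ol
Product: 5 (2Z)-4-(TBSO)-1-(TBDPSO)-2-methylbut-2-ene
Conditions: TBDPSCl, imidazole, CH2Cl2, 0 °C to rt
Reagents that add atoms: tert-butyl(chloro)diphenylsilane, CC(C)(C)[Si](Cl)(c1ccccc1)c1ccccc1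
Why: Standard silylation of a primary alcohol. The TBDPS ether is chosen because it should survive the acidic methanolysis of step 4, the strong acid and methanol of step 11 and the aqueous acid of step 12.

Step 4
Reactants: 5 (2Z)-4-(TBSO)-1-(TBDPSO)-2-methylbut-2-ene
Product: 6 (2Z)-4-(TBDPSO)-3-methylbut-2-en-1-ol
Conditions: CSA (cat.), MeOH/CH2Cl2, 0 °C
Reagents that add atoms: none
Why: Acid-catalysed methanolysis cleaves a primary TBS ether much faster than the bulkier TBDPS ether, a routine selective desilylation.

Step 5
Reactants: 6 (2Z)-4-(TBDPSO)-3-methylbut-2-en-1-ol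
Product: 7 (2Z)-4-bromo-1-(TBDPSO)-2-methylbut-2-ene
Conditions: CBr4, PPh3, CH2Cl2, −20 to 0 °C; used at once
Reagents that add atoms: tetrabromomethane, BrC(Br)(Br)Br
Why: Appel reaction: bromide displaces the alkoxyphosphonium group at the primary allylic carbon in an SN2 sense under neutral conditions, which should keep the Z alkene. The bromide is used cold and without storage to avoid allylic equilibration.

Step 6
Reactants: 8 3,4-dihydroxybenzaldehyde
Product: 9 3,4-bis(TBSO)benzaldehyde
Conditions: TBSCl (2.4 equiv), imidazole, DMF, rt
Reagents that add atoms: tert-butyl(chloro)dimethylsilane, CC(C)(C)[Si](C)(C)Cl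
Why: Exhaustive silylation of both phenols. Silyl ethers keep the ring electron-rich enough for the later cycloaddition and come off under non-basic fluoride conditions.

Step 7
Reactants: 9 3,4-bis(TBSO)benzaldehyde
Product: 10 3,4-bis(TBSO)styrene
Conditions: Ph3PCH3Br, NaN(SiMe3)2, THF, 0 °C; then 9, 0 °C to rt
Reagents that add atoms: methyltriphenylphosphonium bromide, C[P+](c1ccccc1)(c1ccccc1)c1ccccc1.[Br-]
Why: Wittig methylenation with the non-stabilised ylide; aryl silyl ethers should tolerate the ylide at 0 °C.

Step 8
Reactants: 11 2,4,6-trihydroxybenzaldehyde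
Product: 12 2,6-dihydroxy-4-methoxybenzaldehyde
Conditions: MeI (1.0 equiv), K2CO3 (1.0 equiv), acetone, rt
Reagents that add atoms: iodomethane, CI
Why: Williamson etherification: the 4-OH is para to the formyl group and not chelated, so it is the most acidic and most exposed phenol and should be methylated first with one equivalent of base and electrophile.

Step 9
Reactants: 12 2,6-dihydroxy-4-methoxybenzaldehyde; 7 (2Z)-4-bromo-1-(TBDPSO)-2-methylbut-2-ene
Product: 13 2,6-dihydroxy-4-methoxy-3-[(2Z)-4-(TBDPSO)-3-methylbut-2-en-1-yl]benzaldehyde
Conditions: DBU (1.1 equiv on 7), THF, 0 °C to rt; 12 in excess (2.5 equiv), recovered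
Reagents that add atoms: none
Why: C-Allylation of an ambident acylphloroglucinol phenoxide: the hydrogen-bonded amidinium phenoxide ion pair in weakly polar THF should react through ring carbon. C3 and C5 of 12 are equivalent, so one mono-C-alkyl product is possible, and SN2 attack at the primary allylic bromide keeps the Z geometry.

Step 10
Reactants: 13 2,6-dihydroxy-4-methoxy-3-[(2Z)-4-(TBDPSO)-3-methylbut-2-en-1-yl]benzaldehyde
Product: 14 6-(TBSO)-2-hydroxy-4-methoxy-3-[(2Z)-4-(TBDPSO)-3-methylbut-2-en-1-yl]benzaldehyde
Conditions: TBSCl (1.05 equiv), imidazole, CH2Cl2, 0 °C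
Reagents that add atoms: tert-butyl(chloro)dimethylsilane, CC(C)(C)[Si](C)(C)Cl
Why: Sterically controlled mono-silylation: the C6 hydroxyl lies between the formyl group and a ring hydrogen, whereas the C2 hydroxyl is buttressed between the formyl group and the chain and is the stronger hydrogen-bond donor to the carbonyl, so one equivalent of silyl chloride should take the exposed phenol.

Step 11
Reactants: 14 6-(TBSO)-2-hydroxy-4-methoxy-3-[(2Z)-4-(TBDPSO)-3-methylbut-2-en-1-yl]benzaldehyde; 10 3,4-bis(TBSO)styrene
Product: 17 (2S,4S)-2-[3,4-bis(TBSO)phenyl]-5-(TBSO)-4,7-dimethoxy-8-[(2Z)-4-(TBDPSO)-3-methylbut-2-en-1-yl]chromane (2,4-cis), via dimethyl acetal 15 (not isolated), via methoxy o-quinone methide 16 (not isolated)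
Conditions: HC(OMe)3 (2 equiv), chiral BINOL-derived N-triflyl imidodiphosphorimidate (5 mol%), 10 (3 equiv), 5 Å MS, toluene, −40 to −20 °C
Reagents that add atoms: trimethyl orthoformate, COC(OC)OC
Why: Proposed new method: acid-catalysed exchange with the orthoformate turns 14 into acetal 15, which loses methanol to the O-methyl o-quinone methide 16, present under the strong acid as a 2-hydroxybenzyl oxocarbenium ion paired (and hydrogen-bonded through its phenol) with the chiral imidodiphosphorimidate anion; the closest known reaction types are the acid-promoted three-component union of salicylaldehydes, orthoformates and styrenes to racemic 4-alkoxyflavans and the chiral Brønsted acid [4+2] addition of 4-aryl o-quinone methides to styrenes, so asymmetric induction on a 4-alkoxy methide is the unprecedented element. The terminal CH2 of 10 attacks the methide carbon (C3–C4) and the phenolic oxygen then collapses on the developing benzylic cation (O1–C2), an asynchronous inverse-demand oxa-[4+2] that closes the six-membered ring C in one operation. C4 is set by the face of the ion-paired oxocarbenium that the styrene approaches inside the confined anion, and C2 is set relative to C4 in the ring closure, where the arrangement with aryl and methoxy both pseudo-equatorial gives the 2,4-cis adduct, so the absolute configuration at C2 derives from the catalyst. Regiochemistry follows polarity (nucleophilic styrene terminus to the electrophilic methide carbon, oxygen to the cation-stabilising benzylic carbon), and site selectivity is secured because only the phenol next to the chain is free, so the chain ends at C8. Chemoselectivity for 10 over the chain alkene rests on the greater nucleophilicity of the para-silyloxystyrene, the inductive deactivation of the trisubstituted alkene by its allylic silyloxy group and the excess of 10, while low temperature restrains acid-induced closure of the free phenol onto the chain. Any trans isomer is removed by chromatography before step 12, because a trans adduct formed through the same facial approach has the opposite configuration at C2.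

Step 12
Reactants: 17 (2S,4S)-2-[3,4-bis(TBSO)phenyl]-5-(TBSO)-4,7-dimethoxy-8-[(2Z)-4-(TBDPSO)-3-methylbut-2-en-1-yl]chromane
Product: 18 (2S)-2-[3,4-bis(TBSO)phenyl]-5-(TBSO)-7-methoxy-8-[(2Z)-4-(TBDPSO)-3-methylbut-2-en-1-yl]chroman-4-ol (mixture of C4 epimers)
Conditions: PPTS (cat.), THF/H2O, rt; crude product taken on directly
Reagents that add atoms: water, O
Why: SN1 hydrolysis of a benzylic methyl ether: three ring oxygens stabilise the C4 cation, so mild acid suffices and the large excess of water should capture it. The conditions are too mild for aryl TBS and alkyl TBDPS ethers to be lost, and C2 is not involved.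

Step 13
Reactants: 18 (2S)-2-[3,4-bis(TBSO)phenyl]-5-(TBSO)-7-methoxy-8-[(2Z)-4-(TBDPSO)-3-methylbut-2-en-1-yl]chroman-4-ol
Product: 19 (2S)-2-[3,4-bis(TBSO)phenyl]-5-(TBSO)-7-methoxy-8-[(2Z)-4-(TBDPSO)-3-methylbut-2-en-1-yl]chroman-4-one
Conditions: Dess–Martin periodinane, NaHCO3, CH2Cl2, 0 °C to rt
Reagents that add atoms: none
Why: Dess–Martin oxidation of a secondary benzylic alcohol. Both C4 epimers converge on one ketone, and the buffered, non-basic conditions should spare the alkene, the silyl ethers and the C2 centre.

Step 14
Reactants: 19 (2S)-2-[3,4-bis(TBSO)phenyl]-5-(TBSO)-7-methoxy-8-[(2Z)-4-(TBDPSO)-3-methylbut-2-en-1-yl]chroman-4-one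
Product: 20 (2S)-2-(3,4-dihydroxyphenyl)-5-hydroxy-8-[(2Z)-4-hydroxy-3-methylbut-2-en-1-yl]-7-methoxychroman-4-one
Conditions: HF·pyridine (excess), pyridine, THF, 0 °C to rt
Reagents that add atoms: none
Why: Fluoride-mediated cleavage of all four silyl ethers in a mildly acidic medium. Base is avoided because it would open ring C by retro-oxa-Michael reaction and racemise C2; no phenol adjacent to the chain is set free, so the Z-allylic alcohol has no partner for cyclisation.

## Compound list

1 | (tert-butyldimethylsilyloxy)acetaldehyde | O=CCO[Si](C)(C)C(C)(C)C | starting material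
2 | methyl 2-[bis(2,2,2-trifluoroethoxy)phosphoryl]propanoate | COC(=O)C(C)P(=O)(OCC(F)(F)F)OCC(F)(F)F | starting material
3 | methyl (2Z)-4-[(tert-butyldimethylsilyl)oxy]-2-methylbut-2-enoate | COC(=O)/C(C)=C\CO[Si](C)(C)C(C)(C)C | intermediate
4 | (2Z)-4-[(tert-butyldimethylsilyl)oxy]-2-methylbut-2-en-1-ol | OC/C(C)=C\CO[Si](C)(C)C(C)(C)C | intermediate
5 | (2Z)-4-[(tert-butyldimethylsilyl)oxy]-1-[(tert-butyldiphenylsilyl)oxy]-2-methylbut-2-ene | CC(C)(C)[Si](C)(C)OC/C=C(/C)CO[Si](c1ccccc1)(c1ccccc1)C(C)(C)C | intermediate
6 | (2Z)-4-[(tert-butyldiphenylsilyl)oxy]-3-methylbut-2-en-1-ol | OC/C=C(/C)CO[Si](c1ccccc1)(c1ccccc1)C(C)(C)C | intermediate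
7 | (2Z)-4-bromo-1-[(tert-butyldiphenylsilyl)oxy]-2-methylbut-2-ene | BrC/C=C(/C)CO[Si](c1ccccc1)(c1ccccc1)C(C)(C)C | intermediate
8 | 3,4-dihydroxybenzaldehyde | O=Cc1ccc(O)c(O)c1 | starting material
9 | 3,4-bis[(tert-butyldimethylsilyl)oxy]benzaldehyde | O=Cc1ccc(O[Si](C)(C)C(C)(C)C)c(O[Si](C)(C)C(C)(C)C)c1 | intermediate
10 | 3,4-bis[(tert-butyldimethylsilyl)oxy]styrene | C=Cc1ccc(O[Si](C)(C)C(C)(C)C)c(O[Si](C)(C)C(C)(C)C)c1 | intermediate
11 | 2,4,6-trihydroxybenzaldehyde | O=Cc1c(O)cc(O)cc1O | starting material
12 | 2,6-dihydroxy-4-methoxybenzaldehyde | COc1cc(O)c(C=O)c(O)c1 | intermediate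
13 | 2,6-dihydroxy-4-methoxy-3-{(2Z)-4-[(tert-butyldiphenylsilyl)oxy]-3-methylbut-2-en-1-yl}benzaldehyde | O=Cc1c(O)cc(OC)c(C/C=C(/C)CO[Si](c2ccccc2)(c2ccccc2)C(C)(C)C)c1O | intermediate
14 | 6-[(tert-butyldimethylsilyl)oxy]-2-hydroxy-4-methoxy-3-{(2Z)-4-[(tert-butyldiphenylsilyl)oxy]-3-methylbut-2-en-1-yl}benzaldehyde | O=Cc1c(O)c(C/C=C(/C)CO[Si](c2ccccc2)(c2ccccc2)C(C)(C)C)c(OC)cc1O[Si](C)(C)C(C)(C)C | intermediate
15 | 3-[(tert-butyldimethylsilyl)oxy]-2-(dimethoxymethyl)-5-methoxy-6-{(2Z)-4-[(tert-butyldiphenylsilyl)oxy]-3-methylbut-2-en-1-yl}phenol (dimethyl acetal of 14) | COC(OC)c1c(O)c(C/C=C(/C)CO[Si](c2ccccc2)(c2ccccc2)C(C)(C)C)c(OC)cc1O[Si](C)(C)C(C)(C)C | intermediate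
16 | 5-[(tert-butyldimethylsilyl)oxy]-3-methoxy-6-(methoxymethylidene)-2-{(2Z)-4-[(tert-butyldiphenylsilyl)oxy]-3-methylbut-2-en-1-yl}cyclohexa-2,4-dien-1-one (drawn neutral; it reacts as its O-protonated ion pair; enol ether geometry not defined) | COC=C1C(=O)C(C/C=C(/C)CO[Si](c2ccccc2)(c2ccccc2)C(C)(C)C)=C(OC)C=C1O[Si](C)(C)C(C)(C)C | intermediate
17 | (2S,4S)-2-{3,4-bis[(tert-butyldimethylsilyl)oxy]phenyl}-5-[(tert-butyldimethylsilyl)oxy]-4,7-dimethoxy-8-{(2Z)-4-[(tert-butyldiphenylsilyl)oxy]-3-methylbut-2-en-1-yl}chromane (2,4-cis) | COc1cc(O[Si](C)(C)C(C)(C)C)c2c(c1C/C=C(/C)CO[Si](c3ccccc3)(c3ccccc3)C(C)(C)C)O[C@H](c1ccc(O[Si](C)(C)C(C)(C)C)c(O[Si](C)(C)C(C)(C)C)c1)C[C@@H]2OC | intermediate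
18 | (2S)-2-{3,4-bis[(tert-butyldimethylsilyl)oxy]phenyl}-5-[(tert-butyldimethylsilyl)oxy]-7-methoxy-8-{(2Z)-4-[(tert-butyldiphenylsilyl)oxy]-3-methylbut-2-en-1-yl}chroman-4-ol (C4 epimers) | COc1cc(O[Si](C)(C)C(C)(C)C)c2c(c1C/C=C(/C)CO[Si](c3ccccc3)(c3ccccc3)C(C)(C)C)O[C@H](c1ccc(O[Si](C)(C)C(C)(C)C)c(O[Si](C)(C)C(C)(C)C)c1)CC2O | intermediate
19 | (2S)-2-{3,4-bis[(tert-butyldimethylsilyl)oxy]phenyl}-5-[(tert-butyldimethylsilyl)oxy]-7-methoxy-8-{(2Z)-4-[(tert-butyldiphenylsilyl)oxy]-3-methylbut-2-en-1-yl}chroman-4-one | COc1cc(O[Si](C)(C)C(C)(C)C)c2c(c1C/C=C(/C)CO[Si](c3ccccc3)(c3ccccc3)C(C)(C)C)O[C@H](c1ccc(O[Si](C)(C)C(C)(C)C)c(O[Si](C)(C)C(C)(C)C)c1)CC2=O | intermediate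
20 | (2S)-2-(3,4-dihydroxyphenyl)-5-hydroxy-8-[(2Z)-4-hydroxy-3-methylbut-2-en-1-yl]-7-methoxychroman-4-one | COc1cc(O)c2c(c1C/C=C(/C)CO)O[C@H](c1ccc(O)c(O)c1)CC2=O | target

## Step count and least certain steps

Total: 14 steps. Longest linear sequence: 11 steps (steps 1 to 5, then 9 to 14).

**Step 11 (key step, new method).** The most likely failures are:
- poor facial selectivity, because the strongly stabilised oxocarbenium ion may pair only loosely with the chiral anion or react through an uncatalysed background path;
- slow addition, because a trioxygenated oxocarbenium ion is a weak electrophile;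
- acid-induced closure of the free phenol onto the chain alkene before the cycloaddition;
- re-ionisation of the adduct at O1–C2, which would erode the configuration at C2.

The fallback uses known chemistry only. It sets out from 14 and 10, which are combined with HC(OMe)3 and an achiral strong acid (Tf2NH, CH2Cl2, −40 °C) in the known racemic three-component mode to give the racemic 2,4-cis 4-methoxyflavan F1. Hydrolysis as in step 12 gives the racemic flavan-4-ol F2 and oxidation as in step 13 gives the racemic silyl-protected flavanone F3. Preparative chromatography on a polysaccharide chiral stationary phase then separates 19 from its (2R) enantiomer F4, and the route is rejoined at 19.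

**Step 9.** The likely failures are competing O-alkylation, double alkylation and partial loss of the Z geometry through allylic transposition of the bromide. The fallback sets out from 12 and 7. Alkylation on oxygen (K2CO3, acetone) gives the aryl allyl ether 2-hydroxy-4-methoxy-6-{[(2Z)-4-(TBDPSO)-3-methylbut-2-en-1-yl]oxy}benzaldehyde F5. An acidic aluminosilicate clay (montmorillonite) in CH2Cl2 should then move the allyl group from oxygen to ring carbon by a 1,3-shift. Migration to either the ortho or the para carbon gives the same compound, because the two positions become equivalent once both phenols are free, and the route is rejoined at 13.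

**Step 10.** The likely failure is silylation at the wrong phenol or at both. The fallback sets out from 12 and 7 and passes through F5 as above. Silylation of its single free phenol (TBSCl, imidazole) gives 2-(TBSO)-4-methoxy-6-{[(2Z)-4-(TBDPSO)-3-methylbut-2-en-1-yl]oxy}benzaldehyde F6 with no choice of site. The clay-promoted 1,3-shift to the ortho carbon then sets free the phenol next to the chain, and the route is rejoined at 14. Here only ortho migration is productive.

**Step 12.** The likely failures are elimination from the C4 cation towards C3, attack of the cation on ring A of a second molecule, and opening of the cation at O1–C2 with loss of configuration. The fallback sets out from 17 and reaches 19 directly by oxidative cleavage of the benzylic methyl ether with DDQ in wet CH2Cl2 at 0 °C. This is a known reaction of electron-rich benzylic methyl ethers, but it must here compete with hydride abstraction at the C8 methylene, which is why it is not the first choice. It makes no new compound and skips 18.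

## Further compounds

F1 | step 11 | racemic (2RS,4RS)-2-[3,4-bis(TBSO)phenyl]-5-(TBSO)-4,7-dimethoxy-8-[(2Z)-4-(TBDPSO)-3-methylbut-2-en-1-yl]chromane (2,4-cis) | COc1cc(O[Si](C)(C)C(C)(C)C)c2c(c1C/C=C(/C)CO[Si](c3ccccc3)(c3ccccc3)C(C)(C)C)OC(c1ccc(O[Si](C)(C)C(C)(C)C)c(O[Si](C)(C)C(C)(C)C)c1)CC2OC
F2 | step 11 | racemic 2-[3,4-bis(TBSO)phenyl]-5-(TBSO)-7-methoxy-8-[(2Z)-4-(TBDPSO)-3-methylbut-2-en-1-yl]chroman-4-ol | COc1cc(O[Si](C)(C)C(C)(C)C)c2c(c1C/C=C(/C)CO[Si](c3ccccc3)(c3ccccc3)C(C)(C)C)OC(c1ccc(O[Si](C)(C)C(C)(C)C)c(O[Si](C)(C)C(C)(C)C)c1)CC2O
F3 | step 11 | racemic 2-[3,4-bis(TBSO)phenyl]-5-(TBSO)-7-methoxy-8-[(2Z)-4-(TBDPSO)-3-methylbut-2-en-1-yl]chroman-4-one | COc1cc(O[Si](C)(C)C(C)(C)C)c2c(c1C/C=C(/C)CO[Si](c3ccccc3)(c3ccccc3)C(C)(C)C)OC(c1ccc(O[Si](C)(C)C(C)(C)C)c(O[Si](C)(C)C(C)(C)C)c1)CC2=O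
F4 | step 11 | (2R)-2-[3,4-bis(TBSO)phenyl]-5-(TBSO)-7-methoxy-8-[(2Z)-4-(TBDPSO)-3-methylbut-2-en-1-yl]chroman-4-one | COc1cc(O[Si](C)(C)C(C)(C)C)c2c(c1C/C=C(/C)CO[Si](c3ccccc3)(c3ccccc3)C(C)(C)C)O[C@@H](c1ccc(O[Si](C)(C)C(C)(C)C)c(O[Si](C)(C)C(C)(C)C)c1)CC2=O
F5 | step 9 | 2-hydroxy-4-methoxy-6-{[(2Z)-4-[(tert-butyldiphenylsilyl)oxy]-3-methylbut-2-en-1-yl]oxy}benzaldehyde | O=Cc1c(O)cc(OC)cc1OC/C=C(/C)CO[Si](c1ccccc1)(c1ccccc1)C(C)(C)C
F6 | step 10 | 2-[(tert-butyldimethylsilyl)oxy]-4-methoxy-6-{[(2Z)-4-[(tert-butyldiphenylsilyl)oxy]-3-methylbut-2-en-1-yl]oxy}benzaldehyde | O=Cc1c(O[Si](C)(C)C(C)(C)C)cc(OC)cc1OC/C=C(/C)CO[Si](c1ccccc1)(c1ccccc1)C(C)(C)C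
F0 | step 12 | none | none
A1 | alternative 1 | 5-ethoxy-3-methoxy-2-{(2Z)-4-[(tert-butyldimethylsilyl)oxy]-3-methylbut-2-en-1-yl}phenol | CCOc1cc(OC)c(C/C=C(/C)CO[Si](C)(C)C(C)(C)C)c(O)c1
A2 | alternative 1 | 3-ethoxycyclobut-2-en-1-one | CCOC1=CC(=O)C1
A3 | alternative 1 | tert-butyl{[(2Z)-6-methoxy-2-methylhex-2-en-5-yn-1-yl]oxy}dimethylsilane | COC#CC/C=C(/C)CO[Si](C)(C)C(C)(C)C
A4 | alternative 2 | (2S)-2-{3,4-bis[(tert-butyldimethylsilyl)oxy]phenyl}-5-hydroxy-7-methoxy-8-{(2Z)-4-[(tert-butyldimethylsilyl)oxy]-3-methylbut-2-en-1-yl}chroman-4-one | COc1cc(O)c2c(c1C/C=C(/C)CO[Si](C)(C)C(C)(C)C)O[C@H](c1ccc(O[Si](C)(C)C(C)(C)C)c(O[Si](C)(C)C(C)(C)C)c1)CC2=O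
A5 | alternative 2 | (2S)-2-{3,4-bis[(tert-butyldimethylsilyl)oxy]phenyl}-5-bromo-2,3-dihydro-4H-pyran-4-one | O=C1C[C@@H](c2ccc(O[Si](C)(C)C(C)(C)C)c(O[Si](C)(C)C(C)(C)C)c2)OC=C1Br
A6 | alternative 2 | (6Z)-8-[(tert-butyldimethylsilyl)oxy]-1,3-dimethoxy-7-methyl-1-[(trimethylsilyl)oxy]octa-1,3,6-triene | COC(O[Si](C)(C)C)=CC(OC)=CC/C=C(/C)CO[Si](C)(C)C(C)(C)C
A7 | alternative 3 | (2S)-2-[3,4-bis(acetyloxy)phenyl]-5-[(tert-butyldimethylsilyl)oxy]-7-methoxy-8-{(2Z)-4-[(tert-butyldimethylsilyl)oxy]-3-methylbut-2-en-1-yl}chroman-4-one | COc1cc(O[Si](C)(C)C(C)(C)C)c2c(c1C/C=C(/C)CO[Si](C)(C)C(C)(C)C)O[C@H](c1ccc(OC(C)=O)c(OC(C)=O)c1)CC2=O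
A8 | alternative 3 | (3S)-3-[3,4-bis(acetyloxy)phenyl]-3-(5-[(tert-butyldimethylsilyl)oxy]-3-methoxy-2-{(2Z)-4-[(tert-butyldimethylsilyl)oxy]-3-methylbut-2-en-1-yl}phenoxy)propanoic acid | OC(=O)C[C@H](Oc1cc(O[Si](C)(C)C(C)(C)C)cc(OC)c1C/C=C(/C)CO[Si](C)(C)C(C)(C)C)c1ccc(OC(C)=O)c(OC(C)=O)c1
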